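Watch how fast the second nucleophile falls while the substrate turns into intermediate.

| setting | Wednesday's | Thursday's | Sunday's | Monday's | Tuesday's |
|---|---|---|---|---|---|
| substrate | 0.21 M (fed, over 0.20 s) | 0.21 M | 0.21 M | 0.21 M (in portions, 3, over 2.0 s) | 0.21 M (fed, over 2.0 s) |
| first nucleophile | 0.231 M | 0.231 M | 0.231 M | 0.231 M | 0.231 M |
| second nucleophile | 0.273 M | 0.273 M (fed, over 2.0 s) | 0.273 M | 0.273 M | 0.273 M |
| time | 5.0 s | 5.0 s | 5.0 s | 5.0 s | 5.0 s |
| remark | all else is in the flask from the start; the feed brings no volume worth counting | all else is in the flask from the start; the feed brings no volume worth counting | everything together at the start | first portion at the start, last at 2.0 s | all else is in the flask from the start; the feed brings no volume worth counting |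

    substrate → intermediate (k1 = 2.3 s⁻¹)
    first nucleophile + intermediate → target (k2 = 8.3 M⁻¹ s⁻¹)
    second nucleophile + intermediate → other capture product (k3 = 8.4 M⁻¹ s⁻¹)
    substrate + target → side product (k4 = 1.7 M⁻¹ s⁻¹)
    2 second nucleophile → homo dimer (k5 = 4.5 M⁻¹ s⁻¹)

- in percentages every species weighs as the substrate in it: one side product counts as two
- two of one species on the left: rate k times its square, two consumed each time
- run time (Wednesday's): 5.0 s

- which flask leads in share of target in target plus other capture product ("all alike" within 1.5 percentage points) (Wednesday's / Thursday's / Sunday's / Monday's / Tuesday's / all alike)
- share of target in target plus other capture product at the end, Wednesday's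
- share of target in target plus other capture product at the end, Thursday's
- share of target in target plus other capture product at the end, Sunday's
- share of target in target plus other capture product at the end, Monday's
- share of target in target plus other capture product at the end, Tuesday's

I turned the constants into times at the charged amounts. The second nucleophile had a first half-life by dimerisation of 0.407 s, and the substrate needed 0.435 s on average to become intermediate, plus 0.5 of any addition time. The capture constants, 8.3 M⁻¹ s⁻¹ and 8.4 M⁻¹ s⁻¹, stood close, so I took the split to follow the two nucleophile concentrations at the moment the intermediate formed.

That gave me one number, the age number, 1.07 for Sunday's flask: the mean wait for intermediate divided by that half-life of the second nucleophile. Counting dimerisation and no other loss, [second nucleophile] has by then fallen by the factor one plus this number. With [first nucleophile] held at its charge, the rate of capture by the first nucleophile over that by the second stands at 0.836 as charged, and in my reckoning this ratio grows by the same factor.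

For Sunday's flask my reckoning came to a ratio of 1.73, a target share of 63.4%. Wednesday's age number of 1.31 gave 1.93 and 65.9%. Tuesday's age number of 3.53 gave 3.78 and 79.1%. Monday's portions arrive on the same mean time as Tuesday's feed, so my number gave those two flasks one share and could not rank them. In Thursday's flask the second nucleophile is itself fed, so the number as built did not apply and I gave no figure.

The forecast named Tuesday's, with 68% for Wednesday's, 70% for Thursday's, 67% for Sunday's, 72.5% for Monday's and 73.5% for Tuesday's, on the ground that “anything that delays intermediate formation favours the target”. It stood above my figures for Sunday's and Wednesday's and below mine for Tuesday's.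

The flasks gave 68.5% for Wednesday's, 68.1% for Thursday's, 66.2% for Sunday's, 76.1% for Monday's and 78.2% for Tuesday's, so Tuesday's led, 2.1 percentage points above Monday's against a margin of 1.5 points, although both carry one age number. In Sunday's flask at 0.292 s, dimerisation used second nucleophile 2.5 times as fast as capture did, and 14 times as fast at 5.00 s. The neighbour of Sunday's with 0.16 M of second nucleophile has an age number of 0.626, which gives a ratio of 2.32, a target share of 69.9%, and that flask stood at 72.3%.

All constants are made up.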